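## Retrosynthetic overview
1. Only functional-group changes separate the target from one tricyclic enyne ketone. These are the four acetates, the 3Z-alkene (from a C3≡C4 alkyne), the spiro-epoxide (from C11=C20 via its diol), the 13,14-diol (from C13=C14) and 9-OH (from a ketone).
2. Key disconnection: C1–C10 and C11–C12 are cut together. A macrocyclising intramolecular Diels–Alder reaction joins the C12=C13–C14=C1 diene to a C9-acyl allene (C10=C11=C20) and closes the cyclohexene and the ten-membered ring in one step.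
3. The Diels–Alder precursor is assembled in one flask from three pieces. A dioxolanone enolate adds to an enynal (C7–C8 aldol), an allenyl Grignard reagent is acylated (C9–C10), and acid closes the lactone.
4. The enynal comes from a C4–C5 Sonogashira coupling of a dienyl alkynol (asymmetric alkynylation sets C2) with a Z-iodoenal made from butynediol. The dioxolanone comes from an Evans syn-aldol of a propionimide with ethyl glyoxylate (sets C8 and C17).
5. Ring order: γ-lactone, then the six- and ten-membered carbocycles together, then the spiro-epoxide.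

Locants and faces:
- C1 is the quaternary carbon (C15 methyl). C2–C10 complete the ten-membered ring, with C16 = CH2O on C5.
- C11–C14 complete the six-membered ring, with C20 on C11.
- C17 (C18 methyl) and C19 (C=O) belong to the lactone.
- β is the face of the six-membered ring that carries C15; α is the opposite face.

Assumption: (S,S)-ProPhenol is taken to give the drawn C2 epimer in step 2; if the sense is opposite, the equally available (R,R)-ligand is used.

## Route

Step 1
Reactants: 1 acrolein; 2 2-(triphenylphosphoranylidene)propanal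
Product: 3 (2E)-2-methylpenta-2,4-dienal
Conditions: CH2Cl2, 0 °C → rt
Reagents that add atoms: none
Why: A Wittig olefination with a stabilised ylide attacks only the aldehyde of acrolein and gives the E-trisubstituted enal, which fixes the C1=C14 geometry (C2 trans to C13).

Step 2
Reactants: 3 (2E)-2-methylpenta-2,4-dienal; 4 ethynyl(trimethyl)silane
Product: 6 (3R,4E)-4-methyl-1-(trimethylsilyl)hepta-4,6-dien-1-yn-3-ol, via methylzinc acetylide 5 (not isolated)
Conditions: Me2Zn, (S,S)-ProPhenol (10 mol %), Ph3P=O (20 mol %), PhMe, 0–4 °C; aq NH4Cl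
Reagents that add atoms: none
Why: In this catalytic asymmetric alkynylation the dinuclear zinc–ProPhenol complex delivers the zinc acetylide 1,2 to one face of the enal, which sets C2.

Step 3
Reactants: 6 (3R,4E)-4-methyl-1-(trimethylsilyl)hepta-4,6-dien-1-yn-3-ol
Product: 7 (3S,4E)-4-methylhepta-4,6-dien-1-yn-3-ol (same spatial arrangement; only the descriptor changes)
Conditions: K2CO3 (cat.), MeOH, 0 °C
Reagents that add atoms: none
Why: Base-catalysed methanolysis of the C(sp)–Si bond (protodesilylation) frees the terminal alkyne without touching the carbinol or the diene.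

Step 4
Reactants: 8 but-2-yne-1,4-diol
Product: 9 4-[(tert-butyldimethylsilyl)oxy]but-2-yn-1-ol
Conditions: TBSCl (0.3 equiv), imidazole, DMF, 0 °C
Reagents that add atoms: tert-butyldimethylsilyl chloride, CC(C)(C)[Si](C)(C)Cl
Why: Statistical monosilylation of the cheap symmetrical diol used in excess differentiates the future C16–O from the future C7–O.

Step 5
Reactants: 9 4-[(tert-butyldimethylsilyl)oxy]but-2-yn-1-ol
Product: 11 (2Z)-4-[(tert-butyldimethylsilyl)oxy]-3-iodobut-2-en-1-ol, via cyclic alkenylaluminate 10 (not isolated)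
Conditions: Red-Al, THF, 0 °C; I2, −78 °C; aq Rochelle salt
Reagents that add atoms: iodine, II
Why: Hydroxyl-directed trans-hydroalumination places aluminium on the distal carbon C5 in a five-membered ate complex, and iodinolysis with retention gives the Z-iodoalkene, so the later C4 substituent ends up cis to C7.

Step 6
Reactants: 11 (2Z)-4-[(tert-butyldimethylsilyl)oxy]-3-iodobut-2-en-1-ol
Product: 12 (2Z)-4-[(tert-butyldimethylsilyl)oxy]-3-iodobut-2-enal
Conditions: MnO2, CH2Cl2, rt
Reagents that add atoms: none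
Why: Neutral MnO2 oxidation of the allylic alcohol stops at the enal and preserves the alkene geometry, the iodide and the silyl ether.

Step 7
Reactants: 7 (3S,4E)-4-methylhepta-4,6-dien-1-yn-3-ol; 12 (2Z)-4-[(tert-butyldimethylsilyl)oxy]-3-iodobut-2-enal
Product: 13 (2E,6R,7E)-3-{[(tert-butyldimethylsilyl)oxy]methyl}-6-hydroxy-7-methyldeca-2,7,9-trien-4-ynal
Conditions: PdCl2(PPh3)2 (3 mol %), CuI (6 mol %), Et3N, THF, rt
Reagents that add atoms: none
Why: Sonogashira coupling of the activated β-iodoenal proceeds at room temperature with retention of alkene geometry, tolerates the free carbinol and forms the C4–C5 bond.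

Step 8
Reactants: 14 (4R)-4-benzyl-3-propanoyl-1,3-oxazolidin-2-one; 15 ethyl glyoxylate
Product: 17 ethyl (2R,3R)-4-[(4R)-4-benzyl-2-oxo-1,3-oxazolidin-3-yl]-2-hydroxy-3-methyl-4-oxobutanoate, via Z-boron enolate 16 (not isolated)
Conditions: Bu2BOTf, Et3N, CH2Cl2, 0 °C; 15, −78 → 0 °C; H2O2, MeOH, pH 7 buffer
Reagents that add atoms: none
Why: In this Evans syn-aldol reaction the Z-boron enolate reacts through a closed chair transition state on the face away from the benzyl group, which sets C8 and C17 in the syn relationship of the target.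

Step 9
Reactants: 17 ethyl (2R,3R)-4-[(4R)-4-benzyl-2-oxo-1,3-oxazolidin-3-yl]-2-hydroxy-3-methyl-4-oxobutanoate
Product: 18 (2R,3R)-2-hydroxy-3-methylbutanedioic acid
Conditions: LiOH, H2O2, THF/H2O, 0 °C → rt; Na2SO3; HCl
Reagents that add atoms: lithium hydroxide, [Li+].[OH-]; hydrogen peroxide, OO
Why: Hydroperoxide cleaves the exocyclic imide carbonyl selectively and hydroxide saponifies the ethyl ester (acyl substitution) under conditions too mild to epimerise C17.

Step 10
Reactants: 18 (2R,3R)-2-hydroxy-3-methylbutanedioic acid; 19 pivalaldehyde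
Product: 20 (2R)-2-[(2R,4R)-2-tert-butyl-5-oxo-1,3-dioxolan-4-yl]propanoic acid (cis-dioxolanone)
Conditions: TsOH (cat.), H2SO4 (cat.), pentane, reflux (Dean–Stark); recrystallisation
Reagents that add atoms: none
Why: Acid-catalysed acetalisation engages the α-hydroxy acid in the five-membered dioxolanone, and the thermodynamically preferred, crystalline cis isomer stores the C8 information in the new acetal centre.

Step 11
Reactants: 20 (2R)-2-[(2R,4R)-2-tert-butyl-5-oxo-1,3-dioxolan-4-yl]propanoic acid; 13 (2E,6R,7E)-3-{[(tert-butyldimethylsilyl)oxy]methyl}-6-hydroxy-7-methyldeca-2,7,9-trien-4-ynal; 21 propargyl bromide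
Product: 25 (3R,4S,5S)-4-(but-3-ynoyl)-4-hydroxy-5-[(1E,5R,6E)-2-{[(tert-butyldimethylsilyl)oxy]methyl}-5-hydroxy-6-methylnona-1,6,8-trien-3-yn-1-yl]-3-methyloxolan-2-one, via dilithio enolate 22 (not isolated), via aldol adduct 23 (not isolated), via keto acid 24 (not isolated)
Conditions: 20, LiHMDS (2.1 equiv), THF, −78 °C; Li alkoxide of 13 (LiHMDS, 1 equiv), −78 °C; H2C=C=CHMgBr (from 21, Mg, cat. HgCl2, Et2O), −78 → −40 °C; 1 M HCl, then TsOH (cat.), CH2Cl2, rt
Reagents that add atoms: none
Why: This is an aldol addition with self-regeneration of the stereocentre in which the enolate is attacked anti to the tert-butyl group (C8, retention) through a closed Zimmerman–Traxler chair that places O7 anti to O8 (C7), the lithium carboxylate then shields C19 so that the allenyl Grignard reagent (SE2′) is acylated only at the dioxolanone carbonyl, and acid releases pivalaldehyde and closes the γ-lactone.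

Step 12
Reactants: 25 the 2,8-diol lactone of step 11
Product: 26 (3R,4S,5S)-5-[(1E,5R,6E)-5-acetoxy-2-{[(tert-butyldimethylsilyl)oxy]methyl}-6-methylnona-1,6,8-trien-3-yn-1-yl]-4-(but-3-ynoyl)-4-hydroxy-3-methyloxolan-2-one
Conditions: Ac2O, pyridine, CH2Cl2, 0 °C
Reagents that add atoms: acetic anhydride, CC(=O)OC(C)=O
Why: Acylation takes the secondary C2 carbinol and leaves the tertiary C8 hydroxyl, and pyridine is too weak a base to isomerise the β,γ-alkynyl ketone.

Step 13
Reactants: 26 the 2-acetate of step 12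
Product: 28 (3R,4S,5S)-5-[(1E,5R,6E)-5-acetoxy-2-{[(tert-butyldimethylsilyl)oxy]methyl}-6-methylnona-1,6,8-trien-3-yn-1-yl]-4-(buta-2,3-dienoyl)-3-methyl-4-[(triethylsilyl)oxy]oxolan-2-one, via TES ether 27 (not isolated)
Conditions: TESOTf, 2,6-lutidine, CH2Cl2, −78 → 0 °C; then Et3N (0.2 equiv), rt
Reagents that add atoms: triethylsilyl triflate, CC[Si](CC)(CC)OS(=O)(=O)C(F)(F)F
Why: The silyl triflate caps the hindered tertiary alcohol, which blocks oxa-Michael closure to a 3(2H)-furanone, and the amine-catalysed prototropic alkyne-to-allene isomerisation then stops at the conjugated allenyl ketone.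

Step 14
Reactants: 28 the allenyl ketone/diene of step 13
Product: 29 tricyclic Diels–Alder adduct (trans-fused cyclohexene/ten-membered enyne; C15 methyl β; H-10 α; C9 ketone; C11=C20 methylene; C13=C14 alkene; 2-OAc; 8-OTES; 16-OTBS)
Conditions: PhMe (0.5 mM), BHT, 110 °C, sealed vessel, 48 h
Reagents that add atoms: none
Why: Proposed new method: a macrocyclising intramolecular Diels–Alder reaction in which the conjugated C10=C11 bond of the slim, strongly activated allenyl ketone adds to the diene with matched polarity (the unsubstituted terminus C12 bonds first to the β-carbon C11 in an asynchronous transition state, which eases the s-cis demand of the inside methyl group, and C1–C10 then closes the quaternary centre), the cis-enyne and the lactone pre-fold the eight-atom tether, H-2 eclipses C1=C14 so that the tether lies on the attacked face and OAc on the other (C1), and the tether allows only the carbonyl-exo mode that gives the trans ring fusion (C10); the closest known reaction types are the macrocyclising intramolecular Diels–Alder reactions that close the eleven-membered ring and the cyclohexene of the cytochalasans and the intermolecular Diels–Alder reactions of allenyl ketones that leave an exocyclic methylene group.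

Step 15
Reactants: 29 tricyclic Diels–Alder adduct
Product: 30 9S-alcohol of 29 (all other centres unchanged)
Conditions: NaBH4, CeCl3·7H2O, MeOH/THF, −78 → −40 °C
Reagents that add atoms: none
Why: In this Luche reduction hydride adds anti to C1 (the largest group on C10, Felkin–Anh) and anti to the C8–OSi bond (polar Felkin–Anh with C7 anti to C10), and both models give 9S while lactone and acetate survive.

Step 16
Reactants: 30 9S-alcohol
Product: 31 pentaol (9-OH; 11α-OH; 13α-OH; 14α-OH; 20-OH; alkyne, C5=C6, 2-OAc, 8-OTES and 16-OTBS retained)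
Conditions: OsO4 (5 mol %), NMO (2.2 equiv), acetone/H2O, 0 °C
Reagents that add atoms: N-methylmorpholine N-oxide, C[N+]1([O-])CCOCC1; water, O
Why: Upjohn syn-dihydroxylation attacks both ring alkenes from the α face opposite the axial C15 methyl group (sets C11, C13 and C14), whereas the trisubstituted C5=C6 alkene is conjugated to the alkyne, flanked by two allylic C–O bonds and therefore slower.

Step 17
Reactants: 31 pentaol
Product: 32 11,20-spiro-epoxide triol (epoxide O α; 9-OH, 13α-OH and 14α-OH free)
Conditions: PPh3, DIAD, THF, 0 °C → rt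
Reagents that add atoms: none
Why: In this Mitsunobu-type cyclodehydration through a 1,3,2-dioxaphospholane the primary C20–O is activated and the tertiary O11 displaces it, so C11 keeps its configuration, and the cis-13,14-diol cannot reach the anti arrangement that epoxide formation needs.

Step 18
Reactants: 32 spiro-epoxide triol
Product: 33 (3Z,5E)-diene triol
Conditions: H2 (1 atm), Lindlar catalyst, quinoline, EtOAc, rt
Reagents that add atoms: none
Why: Lindlar semihydrogenation adds hydrogen syn to the only alkyne and gives the 3Z-alkene, while the poisoned catalyst leaves the trisubstituted alkene, the epoxide and the allylic esters alone.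

Step 19
Reactants: 33 (3Z,5E)-diene triol
Product: 34 2,9,13,14-tetraacetate (8-OTES; 16-OTBS)
Conditions: Ac2O, DMAP, pyridine, rt → 40 °C
Reagents that add atoms: acetic anhydride, CC(=O)OC(C)=O
Why: DMAP-catalysed acylation esterifies the three secondary alcohols, including the axial 14-OH, while O8 and O16 stay silylated.

Step 20
Reactants: 34 2,9,13,14-tetraacetate
Product: 35 CNP0317528.1 (target)
Conditions: TBAF/AcOH (1:1), THF, 0 °C → rt
Reagents that add atoms: none
Why: Buffered fluoride desilylation removes both silyl ethers, and the acetic acid buffer suppresses acetate migration and epoxide opening.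

## Compound list
1 | acrolein | C=CC=O | starting material
2 | 2-(triphenylphosphoranylidene)propanal | CC(C=O)=P(c1ccccc1)(c1ccccc1)c1ccccc1 | starting material
3 | (2E)-2-methylpenta-2,4-dienal | C=C/C=C(C)/C=O | intermediate
4 | ethynyl(trimethyl)silane | C#C[Si](C)(C)C | starting material
5 | methyl[(trimethylsilyl)ethynyl]zinc | C[Zn]C#C[Si](C)(C)C | intermediate
6 | (3R,4E)-4-methyl-1-(trimethylsilyl)hepta-4,6-dien-1-yn-3-ol | C[Si](C)(C)C#C[C@H](O)/C(C)=C/C=C | intermediate
7 | (3S,4E)-4-methylhepta-4,6-dien-1-yn-3-ol | C#C[C@H](O)/C(C)=C/C=C | intermediate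
8 | but-2-yne-1,4-diol | OCC#CCO | starting material
9 | 4-[(tert-butyldimethylsilyl)oxy]but-2-yn-1-ol | OCC#CCO[Si](C)(C)C(C)(C)C | intermediate
10 | sodium cyclic alkenylaluminate (O7–Al–C5 five-membered ate complex) | [Na+].COCCO[Al-]1(OCCOC)OCC=C1CO[Si](C)(C)C(C)(C)C | intermediate
11 | (2Z)-4-[(tert-butyldimethylsilyl)oxy]-3-iodobut-2-en-1-ol | OC/C=C(CO[Si](C)(C)C(C)(C)C)\I | intermediate
12 | (2Z)-4-[(tert-butyldimethylsilyl)oxy]-3-iodobut-2-enal | O=C/C=C(CO[Si](C)(C)C(C)(C)C)\I | intermediate
13 | (2E,6R,7E)-3-{[(tert-butyldimethylsilyl)oxy]methyl}-6-hydroxy-7-methyldeca-2,7,9-trien-4-ynal | O=C/C=C(CO[Si](C)(C)C(C)(C)C)\C#C[C@H](O)/C(C)=C/C=C | intermediate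
14 | (4R)-4-benzyl-3-propanoyl-1,3-oxazolidin-2-one | CCC(=O)N1[C@H](Cc2ccccc2)COC1=O | starting material
15 | ethyl glyoxylate | CCOC(=O)C=O | starting material
16 | (Z)-dibutylboron enolate of 14 | C/C=C(\OB(CCCC)CCCC)N1[C@H](Cc2ccccc2)COC1=O | intermediate
17 | ethyl (2R,3R)-4-[(4R)-4-benzyl-2-oxo-1,3-oxazolidin-3-yl]-2-hydroxy-3-methyl-4-oxobutanoate | CCOC(=O)[C@H](O)[C@@H](C)C(=O)N1[C@H](Cc2ccccc2)COC1=O | intermediate
18 | (2R,3R)-2-hydroxy-3-methylbutanedioic acid | OC(=O)[C@H](O)[C@@H](C)C(O)=O | intermediate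
19 | pivalaldehyde | CC(C)(C)C=O | starting material
20 | (2R)-2-[(2R,4R)-2-tert-butyl-5-oxo-1,3-dioxolan-4-yl]propanoic acid | CC(C)(C)[C@@H]1O[C@H]([C@@H](C)C(O)=O)C(=O)O1 | intermediate
21 | propargyl bromide | C#CCBr | starting material
22 | dilithio enolate of 20 (carboxylate and ring enolate) | CC(C)(C)[C@@H]1OC([C@@H](C)C(=O)O[Li])=C(O[Li])O1 | intermediate
23 | C7–C8 aldol adduct (dioxolanone retained; neutral form) | CC(C)(C)[C@@H]1O[C@@]([C@@H](C)C(O)=O)([C@@H](O)/C=C(CO[Si](C)(C)C(C)(C)C)\C#C[C@H](O)/C(C)=C/C=C)C(=O)O1 | intermediate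
24 | open keto acid (but-3-ynoyl ketone at C9; 2-, 7- and 8-OH and C19 acid free) | C#CCC(=O)[C@](O)([C@@H](C)C(O)=O)[C@@H](O)/C=C(CO[Si](C)(C)C(C)(C)C)\C#C[C@H](O)/C(C)=C/C=C | intermediate
25 | 2,8-diol lactone alkynyl ketone (name in step 11) | C#CCC(=O)[C@@]1(O)[C@H](/C=C(CO[Si](C)(C)C(C)(C)C)\C#C[C@H](O)/C(C)=C/C=C)OC(=O)[C@@H]1C | intermediate
26 | 2-acetate of 25 | C#CCC(=O)[C@@]1(O)[C@H](/C=C(CO[Si](C)(C)C(C)(C)C)\C#C[C@H](OC(C)=O)/C(C)=C/C=C)OC(=O)[C@@H]1C | intermediate
27 | 8-O-TES ether of 26 | C#CCC(=O)[C@@]1(O[Si](CC)(CC)CC)[C@H](/C=C(CO[Si](C)(C)C(C)(C)C)\C#C[C@H](OC(C)=O)/C(C)=C/C=C)OC(=O)[C@@H]1C | intermediate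
28 | allenyl ketone/diene (Diels–Alder precursor; name in step 13) | C=C=CC(=O)[C@@]1(O[Si](CC)(CC)CC)[C@H](/C=C(CO[Si](C)(C)C(C)(C)C)\C#C[C@H](OC(C)=O)/C(C)=C/C=C)OC(=O)[C@@H]1C | intermediate
29 | tricyclic Diels–Alder adduct (C9 ketone) | C1C(=C)[C@@H]2C(=O)[C@@]3(O[Si](CC)(CC)CC)[C@H](/C=C(CO[Si](C)(C)C(C)(C)C)\C#C[C@H](OC(C)=O)[C@@]2(C)C=C1)OC(=O)[C@@H]3C | intermediate
30 | 9S-alcohol | C1C(=C)[C@@H]2[C@H](O)[C@@]3(O[Si](CC)(CC)CC)[C@H](/C=C(CO[Si](C)(C)C(C)(C)C)\C#C[C@H](OC(C)=O)[C@@]2(C)C=C1)OC(=O)[C@@H]3C | intermediate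
31 | 9,11α,13α,14α,20-pentaol | O[C@H]1C[C@](O)(CO)[C@@H]2[C@H](O)[C@@]3(O[Si](CC)(CC)CC)[C@H](/C=C(CO[Si](C)(C)C(C)(C)C)\C#C[C@H](OC(C)=O)[C@@]2(C)[C@H]1O)OC(=O)[C@@H]3C | intermediate
32 | 11,20-spiro-epoxide 9,13,14-triol (alkyne) | O[C@H]1C[C@]2(CO2)[C@@H]2[C@H](O)[C@@]3(O[Si](CC)(CC)CC)[C@H](/C=C(CO[Si](C)(C)C(C)(C)C)\C#C[C@H](OC(C)=O)[C@@]2(C)[C@H]1O)OC(=O)[C@@H]3C | intermediate
33 | (3Z,5E)-diene epoxy triol | O[C@H]1C[C@]2(CO2)[C@@H]2[C@H](O)[C@@]3(O[Si](CC)(CC)CC)[C@H](/C=C(CO[Si](C)(C)C(C)(C)C)\C=C/[C@H](OC(C)=O)[C@@]2(C)[C@H]1O)OC(=O)[C@@H]3C | intermediate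
34 | 2,9,13,14-tetraacetate (8-OTES; 16-OTBS) | CC(=O)O[C@H]1C[C@]2(CO2)[C@@H]2[C@H](OC(C)=O)[C@@]3(O[Si](CC)(CC)CC)[C@H](/C=C(CO[Si](C)(C)C(C)(C)C)\C=C/[C@H](OC(C)=O)[C@@]2(C)[C@H]1OC(C)=O)OC(=O)[C@@H]3C | intermediate
35 | CNP0317528.1 | CC(=O)O[C@H]1C[C@]2(CO2)[C@@H]2[C@H](OC(C)=O)[C@@]3(O)[C@H](/C=C(CO)\C=C/[C@H](OC(C)=O)[C@@]2(C)[C@H]1OC(C)=O)OC(=O)[C@@H]3C | target

## Step count and weak points
Total steps: 20. Longest linear sequence: 14 (steps 1–3, 7, 11–20; the branch through steps 4–6 is equally long).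

**Step 14 (macrocyclising Diels–Alder reaction).** The diene terminus C1 is disubstituted and a ten-membered ring must close. The fallback sets out from 12, 20, 21 and 7 and returns at 29; it separates the two ring closures. The union of step 11 is run with iodoenal 12 in place of 13 and gives the iodovinyl lactone alkynyl ketone F1. Silylation and isomerisation as in step 13 convert it into the iodovinyl allenyl ketone F2. Alkynol 7 is acetylated to the dienynyl acetate F3. An intermolecular Diels–Alder reaction of F2 with F3 (2 M in toluene, 60–80 °C) gives the cyclohexene iodide-alkyne F4; C10 can be equilibrated to the trans isomer through the ketone enol. A high-dilution intramolecular Sonogashira coupling (C4–C5) then closes the ten-membered ring to 29.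

**Step 11 (one-flask aldol, Grignard acylation and lactonisation).** The hindered dioxolanone carbonyl may resist the Grignard reagent or add it twice. The fallback sets out from 20 and 13 and returns at 25; it moves the acyl transfer to an isolated, chelating acyl donor. The aldol mixture is acidified directly, which gives the spiro lactone-dioxolanone F5. The activated dioxolanone alone is opened with N,O-dimethylhydroxylamine and i-PrMgCl at −20 °C to the Weinreb amide lactone F6. Allenylmagnesium bromide then gives 25 by single addition to the chelated amide.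

**Step 16 (double dihydroxylation beside the enyne alkene).** Over-oxidation at C5=C6 or incomplete reaction is possible. The fallback sets out from 30 and returns at 32; it oxidises the two ring alkenes one after the other by different reactions. Buffered mCPBA (1 equiv, −20 °C) epoxidises the more accessible 1,1-disubstituted C11=C20 alkene from the α face to the epoxy cyclohexene F7. OsO4/NMO then dihydroxylates the remaining C13=C14 alkene from the α face to 32, so that 31 and step 17 are bypassed.

## Further compounds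
F1 | step 14 | iodovinyl lactone alkynyl ketone (8-OH free) | C#CCC(=O)[C@@]1(O)[C@H](/C=C(CO[Si](C)(C)C(C)(C)C)\I)OC(=O)[C@@H]1C
F2 | step 14 | iodovinyl allenyl ketone (8-OTES) | C=C=CC(=O)[C@@]1(O[Si](CC)(CC)CC)[C@H](/C=C(CO[Si](C)(C)C(C)(C)C)\I)OC(=O)[C@@H]1C
F3 | step 14 | dienynyl acetate (acetate of 7) | C#C[C@H](OC(C)=O)/C(C)=C/C=C
F4 | step 14 | cyclohexene iodide-alkyne (intermolecular adduct; C1 and C10 as in 29) | C1C(=C)[C@H](C(=O)[C@@]2(O[Si](CC)(CC)CC)[C@H](/C=C(CO[Si](C)(C)C(C)(C)C)\I)OC(=O)[C@@H]2C)[C@@](C)([C@@H](OC(C)=O)C#C)C=C1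
F5 | step 11 | spiro lactone-dioxolanone | CC(C)(C)[C@@H]1O[C@]2(C(=O)O1)[C@H](/C=C(CO[Si](C)(C)C(C)(C)C)\C#C[C@H](O)/C(C)=C/C=C)OC(=O)[C@@H]2C
F6 | step 11 | Weinreb amide lactone | CON(C)C(=O)[C@@]1(O)[C@H](/C=C(CO[Si](C)(C)C(C)(C)C)\C#C[C@H](O)/C(C)=C/C=C)OC(=O)[C@@H]1C
F7 | step 16 | epoxy cyclohexene (11,20-epoxide; C13=C14 retained) | C1[C@]2(CO2)[C@@H]2[C@H](O)[C@@]3(O[Si](CC)(CC)CC)[C@H](/C=C(CO[Si](C)(C)C(C)(C)C)\C#C[C@H](OC(C)=O)[C@@]2(C)C=C1)OC(=O)[C@@H]3C
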